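Readings and results are calculated for substances that don't exist, noise included.

1. At early times free enzyme and protic impurity draw on the same starting material. This reckoning takes both as first order in it, so the ratio of their rates contains no starting material.

the same everywhere: free enzyme 10 µM

| charge | starting material | protic impurity | temperature | remark | time |
|---|---|---|---|---|---|
| summer | 41 mM | 8.7 mM | 44 °C | run made earlier |  |
| dusk | 64 mM | 8.7 mM | 52 °C | run made earlier |  |
| oak | 29 mM | 8.70 mM | 40 °C |  | 5.0 h |
| maple | 29 mM | 8.70 mM | 55 °C |  | 5.0 h |

| summer: time / h | summer: target / % | dusk: time / min | dusk: target / % |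
|---|---|---|---|
| 0.200 | 60.2 | 8.00 | 64.9 |
| 0.667 | 77.8 | 15.0 | 76.4 |
| 1.00 | 80.6 | 20.0 | 80.2 |
| 1.50 | 81.3 | 30.0 | 83.1 |
| 2.50 | 81.3 | 60.0 | 84.7 |
| 3.00 | 81.2 | 90.0 | 84.9 |

(readings scatter by 0.3 percentage points)

- the earlier runs were read with a standard deviation of 0.3 percentage points
- a reading or a percentage of target counts all its forms, free or not

- the best flask by amount of target, in percent of the starting material charged; "all alike" if 1.5 percentage points covers them all (oak / maple / all alike)
- amount of target at the end, in percent of the starting material charged, oak
- amount of target at the end, in percent of the starting material charged, maple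

2. The bench rule lets each protic impurity remove one starting material, so the yield is one minus the ratio of the charges. That gives 70.0 % for oak. For the summer run it gives 78.8 %, below the plateau read there, 81.3 %.

3. Competition gives a different law. With h the fraction of impurity left after target P is made, h = exp(−P/Q). In the summer run, P is 33.3 mM and the missing 7.67 mM is charged to the impurity, leaving 1.03 mM. A reading's scatter is 0.123 mM, smaller than that remainder. So Q reads 15.6 mM: the exchange amount, a selectivity factor in concentration units, the target made while the impurity falls by a factor e.

4. The bench rule needs the ratio of available target to Q to be large. In oak it is 1.30, which leaves 27.3 % of the impurity, so the rule stops working there.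

5. Two passes for oak give a loss of 6.32 mM, then 6.66 mM, so the yield is 77.0 %. Maple has the same charges, so carrying Q unchanged gives it the same number, and my answer is all alike. The dusk run tests this carrying of Q: there Q gives 86.8 %, above the 84.9 % read.

6. The forecast differs, naming maple as best with 80.7 % for oak and 89.1 % for maple, on an equilibrium that moves with temperature: “This gives K about 2.6 at 40 °C and 5.4 at 55 °C”.

7. The flasks give 78.4 % for oak and 79.3 % for maple at 5.00 h, so the answer is all alike.

    starting material ⇌ dormant form (K = 3.00, k = 0.120 /h, Ea = 97.0 kJ/mol, ΔH = 5.00 kJ/mol)
    starting material + target ⇌ idle adduct, settled at all times (K = 89.0 /M, ΔH = −36.0 kJ/mol)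
    starting material + free enzyme ⇌ complex (K = 25.0 /M, k = 1.50 × 10⁷ /M/h, Ea = 34.0 kJ/mol, ΔH = 5.00 kJ/mol)
    complex → free enzyme + target (k = 38000 /h, Ea = 79.0 kJ/mol)
    starting material + protic impurity → quenched substrate (k = 360 /M/h, Ea = 68.0 kJ/mol)
    free enzyme → unfolded enzyme (k = 0.0370 /h, Ea = 216 kJ/mol)
    (constants at 40 °C)

Oak keeps 32 % of its protic impurity at 5.00 h, against 24.0 % from Q, while quenched substrate stands at 20.5 % of the starting material charged. The neighbouring flask is oak with 73 mM of starting material. There Q leaves 1.64 % of the impurity and gives a yield of 88.3 %. At 5.00 h, that flask holds 86.7 % of target and 2.0 % of its protic impurity.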